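The leftover is what a flask has to work with: the initiator remaining once the impurity has taken its own amount, one for one, told as a fraction of the free monomer charged. The one-for-one is a guess, since no earlier run changes the impurity. The leftover comes to 4.97% in birch and 3.30% in maple.

the same everywhere: free monomer 30 mM
- birch: initiator 2 mM; impurity 0.51 mM; run made earlier
- maple: initiator 1.5 mM; impurity 0.51 mM; run made earlier
- ochre: initiator 3.0 mM; impurity 1.0 mM; time 6.0 h
- green: initiator 3.0 mM; impurity 0.51 mM; time 6.0 h
- violet: initiator 3.0 mM; impurity 0.12 mM; time 6.0 h
- grey: initiator 3.0 mM; impurity 2.0 mM; time 6.0 h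

| run | time / h | monomer in chains / % | free monomer / % |
|---|---|---|---|
| birch | 0.333 | 14.2 | 67.5 |
| birch | 0.833 | 17.7 | 37.5 |
| birch | 1.50 | 22.1 | 17.4 |
| birch | 2.50 | 21.2 | 6.8 |
| birch | 4.00 | 21.7 | 2.2 |
| maple | 0.667 | 10.9 | 49.8 |
| maple | 1.33 | 15.4 | 24.4 |
| maple | 2.00 | 18.1 | 12.8 |
| maple | 3.00 | 19.4 | 4.9 |
| maple | 4.00 | 17.5 | 0 |

(scatter of a reading: 1 percentage point)

- the numbers in the tables scatter with a standard deviation of 1 percentage point
- no earlier run changes the charge of impurity; that part of a forecast is a guess

1. the flasks put in order of amount of monomer in chains, in percent of the free monomer charged, best first, at 6.0 h (ochre / green / violet / grey)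
2. the same order at 80 min (ochre / green / violet / grey)
3. the amount of monomer in chains, in percent of the free monomer charged of the flask you put first, at 6.0 h
4. the amount of monomer in chains, in percent of the free monomer charged of the flask you put last, at 6.0 h

One way to the answer is a straight line through the flat ends of monomer in chains, 21.7% in birch and 18.3% in maple. For violet, with a leftover of 9.60%, the line gives 31.1%. But at no leftover it still gives 11.7%, chains with no initiator to start them, so this way cheats.

The other way goes through the free monomer, taken as a pseudo-first-order loss. At the reading nearest half, its rate constant is 1.18 h⁻¹ in birch and 1.05 h⁻¹ in maple. The pull, the rate constant added per whole fraction of leftover, is therefore 7.94 h⁻¹, and the loss without leftover is 0.783 h⁻¹. The leftover's part of the loss, a selectivity, is pull times leftover over the total: 33.5% in birch and 25.1% in maple. The flat ends hold on average 69.0% of that part.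

This rule vanishes at no leftover and gives 34.0% for violet and 17.4% for grey, with green and ochre between them in that order. At 80 min it leaves 12.7% of the free monomer in violet and 24.7% in grey, less in violet than in grey, so the rule's order is kept for both times.

The forecast, which says of the impurity “I guess it is a poison that removes initiator one-for-one”, gives violet > green > ochre > grey at 6.0 h and violet > green > ochre > grey at 80 min, with a top of 28.5%, lower than the rule's, and a low of 19.5%, higher than the rule's.

Violet comes to 34.8% and grey to 21.4%, in the order violet > green > ochre > grey, and violet > green > ochre > grey at 80 min.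

    initiator + impurity → spent initiator (k = 23.9 L mol⁻¹ s⁻¹)
    free monomer + initiator → living end + monomer in chains (k = 0.824 L mol⁻¹ s⁻¹)
    free monomer + living end → monomer in chains + living end, rate k3*[living end]*[free monomer] (k = 0.0662 L mol⁻¹ s⁻¹)
    free monomer → uncatalysed product (k = 1.60 × 10⁻⁴ s⁻¹)
    free monomer + monomer in chains → side product (k = 0.0102 L mol⁻¹ s⁻¹)

Grey holds 1.46 mM of living end with 23.2% of its impurity unbound, and that living end, as a fraction of the free monomer charged, gives 22.8% through the pull. A neighbour of violet charged with 1.2 mM of initiator has a leftover of 3.60%, the pull gives 18.5%, and that flask holds 17.3% in chains.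

(The numbers in the tables are calculated on assumed constants, noise included.)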